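**Assumption and numbering.** Ring atoms are numbered C1 = C(Me)(homoprenyl), C2=C3, C4 = CH–O‑senecioyl, C5 = C(Me)OH, C6=C7, C8 = C=O, C9 = C(CH2OH), C10 = CH, C11 = CH2. The target is then (1S,4R,5R; 2E,6E,9Z). D‑tartrate acetonide dimethyl ester, homoprenyl bromide, the Still–Gennari phosphonoacetate and TOM‑Cl are taken as catalogue items.

## Retrosynthetic overview

1. Target ⇒ desilylation, C4‑O acylation and acetonide removal from a macrocyclic trienone. The 11‑membered ring (the only carbocycle) is closed last, by ring-closing metathesis at C6=C7.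
2. C8–C10 enone: vinyl‑Grignard acylation at C8 and a Z‑selective Still–Gennari olefination of a C10 aldehyde; the C6 vinyl comes from a Wittig methylenation.
3. Key bond C1–C11 and the quaternary C1: Johnson–Claisen [3,3] rearrangement of a (3R,2E)-allylic alcohol with 1,3‑chirality transfer.
4. C2–C3: Felkin addition of an (E)-alkenylalane (carboalumination of 6‑methylhept‑5‑en‑1‑yne) to a tartrate-derived aldehyde.
5. C4/C5: D‑tartrate acetonide, with the C5 methyl introduced by enolate alkylation with retention. Ring order: dioxolane (bought) → 11‑membered ring (RCM) → dioxolane removed.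

## Route

**Step 1**
Reactants: 1, dimethyl (4S,5S)-2,2-dimethyl-1,3-dioxolane-4,5-dicarboxylate (D‑tartrate acetonide)
Product: 2, dimethyl (4S,5S)-2,2,4-trimethyl-1,3-dioxolane-4,5-dicarboxylate (esters still trans)
Conditions: LDA, THF/DMPU, −78 °C; MeI, −78 → −50 °C
Reagents that add atoms: iodomethane, CI
Why: Seebach-type alkylation of the tartrate-acetonide enolate, where MeI enters cis to the neighbouring ester so the trans-diester is retained and the new quaternary centre (target C5) is set by the surviving tartrate centre (target C4).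

**Step 2**
Reactants: 2
Product: 3, methyl (4S,5S)-5-formyl-2,2,4-trimethyl-1,3-dioxolane-4-carboxylate
Conditions: DIBAL‑H (1.05 eq), CH2Cl2, −78 °C; MeOH, Rochelle salt; used crude
Reagents that add atoms: none
Why: Chemoselective DIBAL half-reduction, in which the ester on the CH carbon reacts faster than the neopentyl-type ester on the quaternary carbon and the chelated Al‑hemiacetal collapses to the aldehyde only on quench.

**Step 3**
Reactants: 4, 5-bromo-2-methylpent-2-ene
Product: 5, 6-methylhept-5-en-1-yne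
Conditions: LiC≡CH·H2NCH2CH2NH2, DMSO, 0 °C → rt
Reagents that add atoms: lithium acetylide–ethylenediamine complex, [Li]C#C.NCCN
Why: SN2 alkylation of acetylide by an unhindered primary bromide.

**Step 4**
Reactants: 3; 5
Product: 6, methyl (4S,5R)-5-[(1R,2E)-1-hydroxy-3,7-dimethylocta-2,6-dien-1-yl]-2,2,4-trimethyl-1,3-dioxolane-4-carboxylate
Conditions: 5, Me3Al (2 eq), Cp2ZrCl2 (0.2 eq), CH2Cl2, 0 °C → rt; then 3, −78 → −20 °C; Rochelle salt; minor C3 epimer removed by chromatography
Reagents that add atoms: trimethylaluminium, C[Al](C)C (supplies the C1 methyl)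
Why: Negishi syn-carboalumination gives the (E)-alkenylalane, and its non-chelating addition to the α‑alkoxy aldehyde follows the polar Felkin–Anh model (ring C–O anti to the nucleophile) to give the 3,4‑anti (3R) carbinol.

**Step 5**
Reactants: 6
Product: 7, methyl (4S,5R)-5-[(1E,3S)-3-(2-ethoxy-2-oxoethyl)-3,7-dimethylocta-1,6-dien-1-yl]-2,2,4-trimethyl-1,3-dioxolane-4-carboxylate
Conditions: MeC(OEt)3 (excess), EtCO2H (cat.), 140 °C, EtOH distilled off
Reagents that add atoms: triethyl orthoacetate, CC(OCC)(OCC)OCC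
Why: Johnson–Claisen [3,3] rearrangement forms the C1–C11 bond; A(1,3) strain holds the dioxolane substituent pseudo-equatorial, giving the E‑C2=C3 alkene and suprafacial transfer of the (3R) carbinol chirality to the (1S) quaternary centre.

**Step 6**
Reactants: 7
Product: 8, (4S,5R)-5-[(1E,3S)-3,7-dimethyl-3-(2-oxoethyl)octa-1,6-dien-1-yl]-2,2,4-trimethyl-1,3-dioxolane-4-carbaldehyde
Conditions: DIBAL‑H (2.3 eq), CH2Cl2, −78 °C; Rochelle salt; used crude
Reagents that add atoms: none
Why: Low-temperature DIBAL reduction stops both esters at the aldehyde level, giving the C10 and C6 aldehydes in one operation.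

**Step 7**
Reactants: 9, methyl 2-[bis(2,2,2-trifluoroethoxy)phosphoryl]acetate
Product: 10, methyl 2-[bis(2,2,2-trifluoroethoxy)phosphoryl]-3-[(triisopropylsilyl)oxy]propanoate (racemic)
Conditions: NaH, THF, 0 °C; TOM‑Cl, Bu4NI (cat.), 0 °C → rt
Reagents that add atoms: (triisopropylsiloxy)methyl chloride, ClCO[Si](C(C)C)(C(C)C)C(C)C
Why: C‑alkylation of the stabilised phosphonoacetate anion by a reactive α‑chloro ether installs the protected hydroxymethyl group.

**Step 8**
Reactants: 8; 10
Product: 11, methyl (2Z,5S,6E)-7-[(4R,5S)-5-formyl-2,2,5-trimethyl-1,3-dioxolan-4-yl]-5-methyl-5-(4-methylpent-3-en-1-yl)-2-{[(triisopropylsilyl)oxy]methyl}hepta-2,6-dienoate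
Conditions: 10 (1.05 eq), KHMDS, 18-crown-6, THF, −78 °C; then 8
Reagents that add atoms: none (new atoms come from 10)
Why: Still–Gennari Z‑selective Horner–Wadsworth–Emmons olefination, where the bulky fully substituted carbanion attacks only the CH2CHO aldehyde and kinetic control places C11 cis to the ester carbon (C8).

**Step 9**
Reactants: 11
Product: 12, methyl (2Z,5S,6E)-7-[(4R,5R)-5-ethenyl-2,2,5-trimethyl-1,3-dioxolan-4-yl]-5-methyl-5-(4-methylpent-3-en-1-yl)-2-{[(triisopropylsilyl)oxy]methyl}hepta-2,6-dienoate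
Conditions: Ph3PCH3Br, KHMDS, THF, −78 → 0 °C
Reagents that add atoms: methyltriphenylphosphonium bromide, C[P+](c1ccccc1)(c1ccccc1)c1ccccc1.[Br-]
Why: Wittig methylenation of the hindered, non-enolisable α‑alkoxy aldehyde; the enoate does not react with the ylide at low temperature.

**Step 10**
Reactants: 12
Product: 13, (4Z,7S,8E)-9-[(4R,5R)-5-ethenyl-2,2,5-trimethyl-1,3-dioxolan-4-yl]-7-methyl-7-(4-methylpent-3-en-1-yl)-4-{[(triisopropylsilyl)oxy]methyl}nona-1,4,8-trien-3-one
Conditions: MeNH(OMe)·HCl, i‑PrMgCl, THF, −20 °C; then CH2=CHMgBr, −20 → 0 °C; inverse quench into cold 1 M HCl (one pot)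
Reagents that add atoms: vinylmagnesium bromide, C=C[Mg]Br
Why: In situ Weinreb amide formation followed by Grignard addition, where the chelated tetrahedral intermediate stops at the ketone and masks the vinyl ketone until work-up, leaving the Z‑alkene untouched.

**Step 11**
Reactants: 13
Product: 14, the macrocyclic acetonide: 11‑membered (2E,6E,9Z)-trien-8-one, (1S,4R,5R), 4,5‑O‑isopropylidene, 9‑CH2OTIPS
Conditions: Grubbs II or Hoveyda–Grubbs II (10 mol %), 1,4-benzoquinone (20 mol %), toluene (1 mM), 80 °C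
Reagents that add atoms: none
Why: Ring-closing metathesis between the C6 vinyl and the vinyl ketone (loss of ethylene) closes the ring and is expected to give the conjugated E‑enone under thermodynamic control, with the internal and trisubstituted alkenes inert.

**Step 12**
Reactants: 14
Product: 15, the 4,5‑diol of 14 (9‑CH2OTIPS retained)
Conditions: AcOH/H2O/THF (3:1:1), 45 °C
Reagents that add atoms: none
Why: Acid-catalysed acetal hydrolysis; the primary TIPS ether and the dienone tolerate aqueous acetic acid.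

**Step 13**
Reactants: 15
Product: 16, the C4 3-methylbut-2-enoate of 15 (5‑OH free, 9‑CH2OTIPS)
Conditions: 3-methylbut-2-enoyl chloride (1.5 eq), pyridine, DMAP (cat.), CH2Cl2, 0 °C
Reagents that add atoms: 3-methylbut-2-enoyl chloride, CC(C)=CC(=O)Cl
Why: DMAP-catalysed acylation is selective for the secondary allylic C4–OH because the tertiary C5–OH is unreactive and the primary OH is silylated.

**Step 14**
Reactants: 16
Product: 17, the target (CID 15817377)
Conditions: HF·pyridine, pyridine/THF, 0 °C → rt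
Reagents that add atoms: none
Why: Buffered fluoride desilylation frees the primary allylic alcohol without the basic conditions that could cause acyl migration or oxa-Michael addition.

## Compound list

1 | dimethyl (4S,5S)-2,2-dimethyl-1,3-dioxolane-4,5-dicarboxylate | COC(=O)[C@H]1OC(C)(C)O[C@@H]1C(=O)OC | starting material
2 | dimethyl (4S,5S)-2,2,4-trimethyl-1,3-dioxolane-4,5-dicarboxylate | COC(=O)[C@H]1OC(C)(C)O[C@]1(C)C(=O)OC | intermediate
3 | methyl (4S,5S)-5-formyl-2,2,4-trimethyl-1,3-dioxolane-4-carboxylate | O=C[C@H]1OC(C)(C)O[C@]1(C)C(=O)OC | intermediate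
4 | 5-bromo-2-methylpent-2-ene | CC(C)=CCCBr | starting material
5 | 6-methylhept-5-en-1-yne | C#CCCC=C(C)C | intermediate
6 | methyl (4S,5R)-5-[(1R,2E)-1-hydroxy-3,7-dimethylocta-2,6-dien-1-yl]-2,2,4-trimethyl-1,3-dioxolane-4-carboxylate | CC(C)=CCC/C(C)=C/[C@@H](O)[C@H]1OC(C)(C)O[C@]1(C)C(=O)OC | intermediate
7 | methyl (4S,5R)-5-[(1E,3S)-3-(2-ethoxy-2-oxoethyl)-3,7-dimethylocta-1,6-dien-1-yl]-2,2,4-trimethyl-1,3-dioxolane-4-carboxylate | CCOC(=O)C[C@](C)(CCC=C(C)C)/C=C/[C@H]1OC(C)(C)O[C@]1(C)C(=O)OC | intermediate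
8 | (4S,5R)-5-[(1E,3S)-3,7-dimethyl-3-(2-oxoethyl)octa-1,6-dien-1-yl]-2,2,4-trimethyl-1,3-dioxolane-4-carbaldehyde | O=CC[C@](C)(CCC=C(C)C)/C=C/[C@H]1OC(C)(C)O[C@]1(C)C=O | intermediate
9 | methyl 2-[bis(2,2,2-trifluoroethoxy)phosphoryl]acetate | COC(=O)CP(=O)(OCC(F)(F)F)OCC(F)(F)F | starting material
10 | methyl 2-[bis(2,2,2-trifluoroethoxy)phosphoryl]-3-[(triisopropylsilyl)oxy]propanoate | COC(=O)C(CO[Si](C(C)C)(C(C)C)C(C)C)P(=O)(OCC(F)(F)F)OCC(F)(F)F | intermediate
11 | methyl (2Z,5S,6E)-7-[(4R,5S)-5-formyl-2,2,5-trimethyl-1,3-dioxolan-4-yl]-5-methyl-5-(4-methylpent-3-en-1-yl)-2-{[(triisopropylsilyl)oxy]methyl}hepta-2,6-dienoate | COC(=O)/C(CO[Si](C(C)C)(C(C)C)C(C)C)=C\C[C@](C)(CCC=C(C)C)/C=C/[C@H]1OC(C)(C)O[C@]1(C)C=O | intermediate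
12 | methyl (2Z,5S,6E)-7-[(4R,5R)-5-ethenyl-2,2,5-trimethyl-1,3-dioxolan-4-yl]-5-methyl-5-(4-methylpent-3-en-1-yl)-2-{[(triisopropylsilyl)oxy]methyl}hepta-2,6-dienoate | COC(=O)/C(CO[Si](C(C)C)(C(C)C)C(C)C)=C\C[C@](C)(CCC=C(C)C)/C=C/[C@H]1OC(C)(C)O[C@]1(C)C=C | intermediate
13 | (4Z,7S,8E)-9-[(4R,5R)-5-ethenyl-2,2,5-trimethyl-1,3-dioxolan-4-yl]-7-methyl-7-(4-methylpent-3-en-1-yl)-4-{[(triisopropylsilyl)oxy]methyl}nona-1,4,8-trien-3-one | C=CC(=O)/C(CO[Si](C(C)C)(C(C)C)C(C)C)=C\C[C@](C)(CCC=C(C)C)/C=C/[C@H]1OC(C)(C)O[C@]1(C)C=C | intermediate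
14 | macrocyclic (1S,4R,5R; 2E,6E,9Z)-trien-8-one, 4,5‑O‑isopropylidene, 9‑CH2OTIPS | CC(C)=CCC[C@]1(C)/C=C/[C@H]2OC(C)(C)O[C@]2(C)/C=C/C(=O)/C(CO[Si](C(C)C)(C(C)C)C(C)C)=C\C1 | intermediate
15 | macrocyclic 4,5‑diol, 9‑CH2OTIPS | CC(C)=CCC[C@]1(C)/C=C/[C@@H](O)[C@](C)(O)/C=C/C(=O)/C(CO[Si](C(C)C)(C(C)C)C(C)C)=C\C1 | intermediate
16 | macrocyclic 4‑O‑(3-methylbut-2-enoate), 5‑OH, 9‑CH2OTIPS | CC(C)=CCC[C@]1(C)/C=C/[C@@H](OC(=O)C=C(C)C)[C@](C)(O)/C=C/C(=O)/C(CO[Si](C(C)C)(C(C)C)C(C)C)=C\C1 | intermediate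
17 | CID 15817377 | CC(C)=CCC[C@]1(C)/C=C/[C@@H](OC(=O)C=C(C)C)[C@](C)(O)/C=C/C(=O)/C(CO)=C\C1 | target

## Step count

- Total steps: 14.
- Longest linear sequence: 12 steps (1 → 2 → 3 → 6 → 7 → 8 → 11 → 12 → 13 → 14 → 15 → 16 → 17). Steps 3 and 7 are single-step side branches.

## Steps most likely to fail

1. **Step 11 (RCM).** Risks are medium-ring strain, a hindered C6 vinyl on the ketal carbon, and uncertain E/Z outcome at C6=C7. Fallback: from 11, convert the C6 aldehyde to the (E)-vinyl iodide (Takai), take the ester to the Z‑enal, close C7–C8 by intramolecular Nozaki–Hiyama–Kishi coupling and oxidise the bis-allylic alcohol, so the alkene geometry is fixed before cyclisation.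
2. **Step 8 (olefination of the dialdehyde).** It must react at one of two aldehydes and give the Z‑alkene with a new α‑CH2OTIPS phosphonate. Fallback: differentiate the termini before the Claisen step by converting the hindered ester of 6 to the vinyl group (DIBAL, then Ph3P=CH2), so only the C10 aldehyde exists when the Still–Gennari reaction is run.
3. **Step 4 (alkenylalane addition).** The Felkin ratio at C3 dictates C1 after the Claisen step, and methyl transfer from aluminium can compete. Fallback: replace addition by acylation and reduction, i.e. make the Weinreb amide selectively at the unhindered ester of 2, add the alkenyllithium (from the carboalumination/iodine-derived vinyl iodide) to give the enone, and set C3 by chelation-controlled Zn(BH4)2 reduction to the anti (3R) alcohol.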